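**Retrosynthetic overview**
1. Both CO2H groups are unmasked last in one RuO4 operation. C4–CO2H comes from a 4α-(2-methylprop-1-enyl) group and the side-chain CO2H from a terminal alkyne.
2. Key disconnection: C4–C5, C9–C10 and C8–OAc are cut together, back to an acyclic (E,E,E)-tetraenyne plus acetic acid. The forward step uses a confined chiral Brønsted acid and no metal. Ring A closes first, ring B second, and acetate capture ends the cascade. All five stereocentres arise here.
3. The dienyl initiator comes from Wittig isopropylidenation of an (E)-2-methylenal, which is made by terminal allylic oxidation of a farnesyl-type trienyne.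
4. The trienyne comes from (E,E)-farnesyl bromide and a propargyl anion equivalent.

Assumption: ring atoms carry labdane numbers (C4 = carboxyl-bearing quaternary carbon, C5/C10 = ring fusion, C8 = acetoxy carbon, C9 = side-chain carbon), and the (S,S) antipode of the catalyst is taken to give the fold drawn; if the sense of induction is opposite, the (R,R) antipode is used.

**Step 1**
Reactants: 1 (2E,6E)-farnesyl bromide [(2E,6E)-1-bromo-3,7,11-trimethyldodeca-2,6,10-triene]; 2 1-(trimethylsilyl)propyne
Product: 5 (5E,9E)-6,10,14-trimethylpentadeca-5,9,13-trien-1-yne, via lithiated silylpropyne 3 (not isolated), via C-silyl trienyne 4 (not isolated)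
Conditions: 2 (1.2 equiv), n-BuLi (1.15 equiv), THF, −78 → −20 °C; 1, −78 °C → rt; then MeOH, K2CO3 (0.3 equiv), rt, same flask
Reagents that add atoms: none
Why: SN2 propargylation of the primary allylic bromide (the C-silyl group blocks the acetylide position and suppresses allenyl coupling) leaves both E-alkenes untouched, catalytic methoxide then cleaves the C(sp)–Si bond, and no stereocentre is formed.

**Step 2**
Reactants: 5 (5E,9E)-6,10,14-trimethylpentadeca-5,9,13-trien-1-yne
Product: 7 (2E,6E,10E)-2,6,10-trimethylpentadeca-2,6,10-trien-14-ynal, via E-allylic alcohol 6 (not isolated)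
Conditions: SeO2 (10 mol %), salicylic acid (10 mol %), t-BuOOH (2.5 equiv), CH2Cl2, 0 °C → rt, stopped at ca. 70 % conversion; aqueous wash; crude, MnO2 (15 equiv), CH2Cl2, rt
Reagents that add atoms: tert-butyl hydroperoxide, CC(C)(C)OO
Why: Catalytic SeO2 allylic oxidation (ene reaction, then [2,3]-sigmatropic shift) picks the most accessible terminal isopropylidene unit and oxidises only its E-methyl group, and MnO2 converges the alcohol/aldehyde mixture to the E-enal without touching the isolated alkenes or the alkyne.

**Step 3**
Reactants: 7 (2E,6E,10E)-2,6,10-trimethylpentadeca-2,6,10-trien-14-ynal; 8 isopropyltriphenylphosphonium iodide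
Product: 10 (5E,9E,13E)-6,10,14,16-tetramethylheptadeca-5,9,13,15-tetraen-1-yne, via isopropylidene ylide 9 (not isolated)
Conditions: 8 (1.3 equiv), n-BuLi (1.25 equiv), THF, 0 °C; 7, −78 °C → rt
Reagents that add atoms: none
Why: Wittig olefination with a non-stabilised symmetrical ylide adds 1,2 to the enal and gives an alkene with no E/Z issue, the slight deficit of base leaves the alkyne C–H alone, and the 13E alkene is retained.

**Step 4**
Reactants: 10 (5E,9E,13E)-6,10,14,16-tetramethylheptadeca-5,9,13,15-tetraen-1-yne; 11 acetic acid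
Product: 13 (1R,2R,4aS,5S,8aS)-1-(but-3-yn-1-yl)-2,5,8a-trimethyl-5-(2-methylprop-1-en-1-yl)decahydronaphthalen-2-yl acetate (trans-decalin; 4α-isobutenyl, 4β-Me, 5α-H, 8α-OAc, 8β-Me, 9α-H, 9β-butynyl, 10β-Me), via allyl cation 12 (not isolated)
Conditions: (S,S)-IDPi (5 mol %; BINOL-derived imidodiphosphorimidate with bulky 3,3'-spirocycloalkyl-fluorenyl walls and a perfluoroarylsulfonyl core), 11 (10 equiv), (CF3)3COH/CH2Cl2 1:1, 0.05 M, −30 °C, 48 h, stopped at full conversion of 10
Reagents that add atoms: none
Why: Proposed new method: an asymmetric, dienyl-initiated and acetic-acid-terminated polyene bicyclisation, in which the confined strong acid protonates the most basic π-system of 10 (C3 of the twisted 2,4-dimethyldienyl terminus rather than the two isolated trisubstituted alkenes) to give the tetraalkylallyl cation 12 as a contact ion pair in the chiral pocket (allylic acetates or diene isomers formed reversibly re-ionise to the same cation), its tertiary terminus C4 is attacked by the C5=C10 alkene and C10 in turn by the C9=C8 alkene through an all-chair anti-periplanar (Stork–Eschenmoser) array with the bulky planar isobutenyl arm equatorial, so the E,E geometry fixes 5α-H/10β-Me/9α-H, the catalyst fixes the absolute fold, and an AcOH molecule hydrogen-bonded to the IDPi anion adds anti at C8 from the open equatorial α face (the β face is blocked by the axial 10-Me) while the terminal alkyne is too poor a π-nucleophile to compete; the closest known reaction types are IDPi-catalysed head-to-tail cyclisation of homofarnesol-type polyenes ended by an internal OH or CO2H group, Johnson allyl-cation-initiated polyene cyclisation with solvent capture, and chiral phosphoric acid/carboxylic acid heterodimer catalysis.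

**Step 5**
Reactants: 13 (1R,2R,4aS,5S,8aS)-1-(but-3-yn-1-yl)-2,5,8a-trimethyl-5-(2-methylprop-1-en-1-yl)decahydronaphthalen-2-yl acetate
Product: 14 (1R,4aS,5R,6R,8aR)-6-acetoxy-5-(2-carboxyethyl)-1,4a,6-trimethyldecahydronaphthalene-1-carboxylic acid (target)
Conditions: RuCl3·xH2O (5 mol %), NaIO4 (9 equiv), EtOAc/MeCN/H2O 2:2:3, rt, 4 h; acidic work-up; recrystallisation (upgrades er)
Reagents that add atoms: sodium periodate, [Na+].[O-]I(=O)(=O)=O; water, O
Why: RuO4 oxidative cleavage (Sharpless conditions) converts the trisubstituted alkene (via the neopentyl aldehyde) and the terminal alkyne into carboxylic acids in the same pot, the tertiary acetate and the saturated trans-decalin are inert under these near-neutral conditions, and nothing is scrambled because C4 is quaternary and no stereocentre is enolisable.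

**Compound list**
1 | (2E,6E)-farnesyl bromide | CC(C)=CCC/C(C)=C/CC/C(C)=C/CBr | starting material
2 | 1-(trimethylsilyl)propyne | CC#C[Si](C)(C)C | starting material
3 | 3-lithio-1-(trimethylsilyl)propyne | [Li]CC#C[Si](C)(C)C | intermediate
4 | trimethyl[(5E,9E)-6,10,14-trimethylpentadeca-5,9,13-trien-1-yn-1-yl]silane | CC(C)=CCC/C(C)=C/CC/C(C)=C/CCC#C[Si](C)(C)C | intermediate
5 | (5E,9E)-6,10,14-trimethylpentadeca-5,9,13-trien-1-yne | CC(C)=CCC/C(C)=C/CC/C(C)=C/CCC#C | intermediate
6 | (2E,6E,10E)-2,6,10-trimethylpentadeca-2,6,10-trien-14-yn-1-ol | OC/C(C)=C/CC/C(C)=C/CC/C(C)=C/CCC#C | intermediate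
7 | (2E,6E,10E)-2,6,10-trimethylpentadeca-2,6,10-trien-14-ynal | O=C/C(C)=C/CC/C(C)=C/CC/C(C)=C/CCC#C | intermediate
8 | isopropyltriphenylphosphonium iodide | CC(C)[P+](c1ccccc1)(c1ccccc1)c1ccccc1.[I-] | starting material
9 | isopropylidenetriphenylphosphorane | CC(C)=P(c1ccccc1)(c1ccccc1)c1ccccc1 | intermediate
10 | (5E,9E,13E)-6,10,14,16-tetramethylheptadeca-5,9,13,15-tetraen-1-yne | CC(C)=C/C(C)=C/CC/C(C)=C/CC/C(C)=C/CCC#C | intermediate
11 | acetic acid | CC(=O)O | starting material
12 | tetraalkylallyl cation from C3-protonation of 10 (ion pair with the IDPi anion) | CC(C)=C[C+](C)CCC/C(C)=C/CC/C(C)=C/CCC#C | intermediate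
13 | (1R,2R,4aS,5S,8aS)-1-(but-3-yn-1-yl)-2,5,8a-trimethyl-5-(2-methylprop-1-en-1-yl)decahydronaphthalen-2-yl acetate | CC(=O)O[C@]1(C)CC[C@@H]2[C@](C)(CCC[C@@]2(C)C=C(C)C)[C@H]1CCC#C | intermediate
14 | (1R,4aS,5R,6R,8aR)-6-acetoxy-5-(2-carboxyethyl)-1,4a,6-trimethyldecahydronaphthalene-1-carboxylic acid | CC(=O)O[C@]1(C)CC[C@@H]2[C@](C)(CCC[C@@]2(C)C(=O)O)[C@H]1CCC(=O)O | target

**Total step count:** 5. **Longest linear sequence:** 5.

**Three steps most likely to fail**

**Step 4 (the proposed new step).**
- Risks:
  - protonation of an internal alkene instead of the dienyl terminus;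
  - proton loss at C8 instead of acetate capture;
  - insufficient er;
  - partial formation of the C4 epimer;
  - acid damage to the isobutenyl group or the tertiary acetate of 13.
- Fallback (sets out from 10, comes back at 13): it uses only classical chemistry. Compound 10 is cyclised under Johnson/Stork–Eschenmoser-type conditions with a stoichiometric achiral acid and acetic acid as co-solvent (H2SO4 or CF3SO3H, 1 equiv, AcOH/CH2Cl2, −20 → 0 °C). Solvent-level acetic acid secures the equatorial capture at C8. The same relative configuration is obtained as a racemate, that is 13 together with the enantiomeric acetate F1. The two are separated by preparative SFC on a chiral stationary phase, and 13 continues into step 5.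

**Step 2.**
- Risks: only modest preference for the terminal alkene over the two internal ones, over-oxidation, and slow propargylic oxidation. The expected yield is about 40 %.
- Fallback (sets out from 5, comes back at 7): the ene oxidation is replaced by a cut-and-rebuild sequence.
  - NBS in aqueous THF at 0 °C gives the terminal bromohydrin F2.
  - K2CO3 in MeOH closes it to the terminal epoxide F3.
  - H5IO6 in THF/Et2O cleaves this to the trisnor aldehyde F4.
  - A stabilised Wittig reaction with 2-(triphenylphosphoranylidene)propanal in hot toluene rebuilds the E-configured enal 7.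

**Step 5.**
- Risks: sluggish cleavage of the terminal alkyne, a stall at the hindered C4 aldehyde, or RuO4 attack on tertiary C–H bonds on long exposure.
- Fallback (sets out from 13, comes back at 14): the two acids are released by separate chemoselective reactions.
  - Gold(I)-catalysed Markovnikov hydration of the alkyne (IPrAuCl/AgSbF6, aqueous dioxane) gives the methyl ketone F5.
  - Ozonolysis with Me2S work-up cleaves only the isobutenyl group to the keto aldehyde F6.
  - Pinnick oxidation gives the keto acid F7.
  - A haloform reaction (NaOBr, aqueous dioxane, 0 °C, then acidification) shortens the methyl ketone to the side-chain acid of 14. The hindered tertiary acetate survives.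

**Further compounds**
F1 | step 4 | (1S,2S,4aR,5R,8aR)-1-(but-3-yn-1-yl)-2,5,8a-trimethyl-5-(2-methylprop-1-en-1-yl)decahydronaphthalen-2-yl acetate (enantiomer of 13) | CC(=O)O[C@@]1(C)CC[C@H]2[C@@](C)(CCC[C@]2(C)C=C(C)C)[C@@H]1CCC#C
F2 | step 2 | (6E,10E)-3-bromo-2,6,10-trimethylpentadeca-6,10-dien-14-yn-2-ol (racemic) | CC(C)(O)C(Br)CC/C(C)=C/CC/C(C)=C/CCC#C
F3 | step 2 | 3-[(3E,7E)-3,7-dimethyldodeca-3,7-dien-11-yn-1-yl]-2,2-dimethyloxirane (racemic) | CC1(C)OC1CC/C(C)=C/CC/C(C)=C/CCC#C
F4 | step 2 | (4E,8E)-4,8-dimethyltrideca-4,8-dien-12-ynal | O=CCC/C(C)=C/CC/C(C)=C/CCC#C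
F5 | step 5 | (1R,2R,4aS,5S,8aS)-2,5,8a-trimethyl-5-(2-methylprop-1-en-1-yl)-1-(3-oxobutyl)decahydronaphthalen-2-yl acetate | CC(=O)O[C@]1(C)CC[C@@H]2[C@](C)(CCC[C@@]2(C)C=C(C)C)[C@H]1CCC(C)=O
F6 | step 5 | (1R,2R,4aR,5R,8aS)-5-formyl-2,5,8a-trimethyl-1-(3-oxobutyl)decahydronaphthalen-2-yl acetate | CC(=O)O[C@]1(C)CC[C@@H]2[C@](C)(CCC[C@@]2(C)C=O)[C@H]1CCC(C)=O
F7 | step 5 | (1R,4aS,5R,6R,8aR)-6-acetoxy-1,4a,6-trimethyl-5-(3-oxobutyl)decahydronaphthalene-1-carboxylic acid | CC(=O)O[C@]1(C)CC[C@@H]2[C@](C)(CCC[C@@]2(C)C(=O)O)[C@H]1CCC(C)=O
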